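**Retrosynthetic overview**
- The target comes from its 9β,10β-epoxide by SmI2 cleavage of C9–O. That epoxy acid comes from the (E)-12-aldehyde by an oxidative carbene-catalysed deconjugation, which makes the acid, sets C11 and moves the alkene to C6=C7.
- The angelate and the C12 oxidation are placed on 9β,10β-epoxy-3β-hydroxyeremophil-7(11)-en-8-one. This comes from eremophila-7(11),9-diene-3,8-dione by α-face hydride delivery and β-face peroxide attack.
- Eremophilane from eudesmane: a 3α,4α-epoxide triggers the 1,2-H (C5 to C4) and 1,2-CH3 (C10 to C5) shifts of the biosynthetic eudesmyl-to-eremophilenyl cation step.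
- Eudesmane from germacrone: a catalytic asymmetric, proton-induced transannular C5–C10 closure.
- Ring order: the ten-membered ring is bought with germacrone. Both six-membered rings form together in step 1, and no later C–C ring closure is needed.

Assumption: germacrone (crystallised from zdravetz oil) and angelic acid count as cheap commercial materials, terpenoid numbering is used (β = the face carrying C14), and for the two chiral organocatalysts (steps 1 and 7) one screening run fixes which enantiomer gives the drawn sense.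

**Step 1**
Reactants: 1 germacrone
Product: 2 (5R,10R)-eudesma-3,7(11)-dien-8-one (trans-fused; 5α-H; 10β-CH3)
Conditions: chiral imidodiphosphorimidate Brønsted acid (IDPi, 3,3'-diaryl-BINOL backbones, N-triflyl; 5 mol %), CHCl3/(CF3)2CHOH 4:1, −40 °C
Reagents that add atoms: none
Why: Proposed new method: the mirror-image crown conformers of planar-chiral germacrone interconvert fast, so a confined chiral acid can protonate C1 of one conformer only (dynamic kinetic resolution), C4=C5 then attacks the C10 cation across the ring through the chair-chair array used in nature (C5–C10 bond, trans fusion, fixing 5α-H and 10β-CH3), and the paired anion removes the axial 3α-H of the C4 cation; the closest known reaction types are the racemic acid-induced cyclisation of germacrone to selinadienones and IDPi-catalysed asymmetric protonation of unactivated olefins in polyene cyclisations.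

**Step 2**
Reactants: 2 (5R,10R)-eudesma-3,7(11)-dien-8-one
Product: 3 (3R,4S,5R,10R)-3α,4α-epoxyeudesm-7(11)-en-8-one
Conditions: mCPBA (1.05 equiv), CH2Cl2, −20 °C
Reagents that add atoms: mCPBA (3-chloroperoxybenzoic acid), OOC(=O)c1cccc(Cl)c1
Why: Prilezhaev epoxidation takes the only electron-rich alkene (the enone alkene is inert) from the α face, because the axial 10β-methyl shields the β face, and this sets C3 and C4.

**Step 3**
Reactants: 3 (3R,4S,5R,10R)-3α,4α-epoxyeudesm-7(11)-en-8-one
Product: 5 (4R,5R)-eremophila-7(11),9-diene-3,8-dione, via isopetasol 4 (not isolated)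
Conditions: BF3·OEt2 (0.3 equiv), CH2Cl2, −78 to −30 °C; then pyridine, Dess–Martin periodinane (1.3 equiv), 23 °C, same flask
Reagents that add atoms: none
Why: Proposed new method: trans-diaxial C4–O opening leaves O on C3 and a tertiary C4 cation in which the equatorial H3 is misaligned while the axial 5α-H and then the axial 10β-CH3 lie parallel to the empty orbital, so suprafacial 1,2-H (giving 4α-H/4β-CH3) and 1,2-CH3 (giving 5β-CH3) shifts copy the biosynthetic eudesmyl-to-eremophilenyl step, loss of the ketone-acidified H9 ends irreversibly in the cross-conjugated dienone, and Dess–Martin oxidation then erases the wrongly configured 3α-carbinol; the closest known reaction types are the Westphalen rearrangement and BF3-induced backbone rearrangements of 5,6-epoxy steroids and epoxyeudesmanes.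

**Step 4**
Reactants: 5 (4R,5R)-eremophila-7(11),9-diene-3,8-dione
Product: 7 (3S,4R,5R,9R,10R)-9β,10β-epoxy-3β-hydroxyeremophil-7(11)-en-8-one, via 3-epi-isopetasol 6 (not isolated)
Conditions: LiBH(s-Bu)3 (1.05 equiv), THF, −78 °C; then MeOH, aq NaOH, 30% H2O2 (6 equiv), 0 °C, same flask
Reagents that add atoms: hydrogen peroxide, OO
Why: The bulky borohydride reduces the only saturated ketone along the equatorial α trajectory (the axial β path is blocked by the syn-axial C5 methyl) to give 3β-OH, and the alkaline peroxide that destroys the borane then performs a Weitz–Scheffer epoxidation of the less substituted C9=C10 enone from the β face, cis to the angular methyl as in 4-en-3-one steroids, setting C9 and C10.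

**Step 5**
Reactants: 7 (3S,4R,5R,9R,10R)-9β,10β-epoxy-3β-hydroxyeremophil-7(11)-en-8-one
Product: 8 (7(11)E)-9β,10β-epoxy-3β-hydroxy-8-oxoeremophil-7(11)-en-12-al (CHO cis to C6, trans to C8)
Conditions: SeO2 (1.3 equiv), 1,4-dioxane, 80 °C
Reagents that add atoms: selenium dioxide, O=[Se]=O
Why: In this Riley allylic oxidation (ene reaction, then 2,3-shift) the ketone has no enolisable α-CH2 (C9 is an oxirane carbon, C7 is sp2) and C6 is neopentyl, so only an enone γ-methyl reacts, and as with β,β-dimethyl enones the methyl trans to the carbonyl is oxidised to the E-enal.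

**Step 6**
Reactants: 8 (7(11)E)-9β,10β-epoxy-3β-hydroxy-8-oxoeremophil-7(11)-en-12-al; 9 angelic acid ((Z)-2-methylbut-2-enoic acid)
Product: 11 (7(11)E)-3β-angeloyloxy-9β,10β-epoxy-8-oxoeremophil-7(11)-en-12-al, via mixed anhydride 10 (not isolated)
Conditions: 9 (3 equiv), 2,4,6-trichlorobenzoyl chloride (3 equiv), Et3N, toluene, 23 °C; then 8, 80 °C
Reagents that add atoms: none
Why: Yamaguchi mixed-anhydride esterification without DMAP acylates the only hydroxyl group with retention at C3 and keeps the Z geometry of the angelate, and it is done before C11 becomes a stereocentre.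

**Step 7**
Reactants: 11 (7(11)E)-3β-angeloyloxy-9β,10β-epoxy-8-oxoeremophil-7(11)-en-12-al
Product: 12 (3S,4R,5R,9R,10R,11R)-3β-angeloyloxy-9β,10β-epoxy-8-oxoeremophil-6-en-12-oic acid
Conditions: chiral aminoindanol-derived N-mesityl triazolium tetrafluoroborate (15 mol %), i-Pr2NEt, 3,3',5,5'-tetra-tert-butyl-4,4'-diphenoquinone (1.1 equiv), H2O (5 equiv), THF, 0 °C
Reagents that add atoms: water, O
Why: Proposed new method: the carbene adds to the aldehyde and the quinone oxidises the Breslow intermediate to the hindered conjugated acyl azolium, whose C6–H is removed to give an azolium dienolate that is protonated at C11 on the face left open by the chiral carbene (11R), and the resulting more electrophilic β,γ-unsaturated acyl azolium (alkene now conjugated to C8=O) is hydrolysed faster than its conjugated isomer; the closest known reaction types are oxidative carbene catalysis of enals with γ-deprotonation to vinyl enolates and enantioselective protonation of azolium enolates.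

**Step 8**
Reactants: 12 (3S,4R,5R,9R,10R,11R)-3β-angeloyloxy-9β,10β-epoxy-8-oxoeremophil-6-en-12-oic acid
Product: 13 (3S,4R,5R,10S,11R)-3β-angeloyloxy-10β-hydroxy-8-oxoeremophil-6-en-12-oic acid (target)
Conditions: SmI2 (2.5 equiv), THF/MeOH, −90 °C, 10 min
Reagents that add atoms: none
Why: In this reductive opening of an α,β-epoxy ketone, divalent samarium forms the ketyl, the α C9–O bond breaks and the enolate is protonated, while the C10–O bond is untouched so 10β-OH keeps its configuration, and the angelate, acid and hindered enone survive at this temperature.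

**Compound list**
1 | germacrone, (1(10)E,4E)-germacra-1(10),4,7(11)-trien-8-one | C/C/1=C\CC(=C(C)C)C(=O)C/C(=C/CC1)/C | starting material
2 | (5R,10R)-eudesma-3,7(11)-dien-8-one | CC1=CCC[C@]2(C)CC(=O)C(=C(C)C)C[C@@H]12 | intermediate
3 | (3R,4S,5R,10R)-3α,4α-epoxyeudesm-7(11)-en-8-one | C[C@@]12O[C@@H]1CC[C@]3(C)CC(=O)C(=C(C)C)C[C@@H]23 | intermediate
4 | isopetasol, (3R,4R,5R)-3α-hydroxyeremophila-7(11),9-dien-8-one | O[C@@H]1CCC2=CC(=O)C(=C(C)C)C[C@]2(C)[C@H]1C | intermediate
5 | (4R,5R)-eremophila-7(11),9-diene-3,8-dione | O=C1CCC2=CC(=O)C(=C(C)C)C[C@]2(C)[C@H]1C | intermediate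
6 | 3-epi-isopetasol, (3S,4R,5R)-3β-hydroxyeremophila-7(11),9-dien-8-one | O[C@H]1CCC2=CC(=O)C(=C(C)C)C[C@]2(C)[C@H]1C | intermediate
7 | (3S,4R,5R,9R,10R)-9β,10β-epoxy-3β-hydroxyeremophil-7(11)-en-8-one | O[C@H]1CC[C@]2(O3)[C@@H]3C(=O)C(=C(C)C)C[C@]2(C)[C@H]1C | intermediate
8 | (7(11)E)-9β,10β-epoxy-3β-hydroxy-8-oxoeremophil-7(11)-en-12-al | O[C@H]1CC[C@]2(O3)[C@@H]3C(=O)/C(=C(/C=O)C)C[C@]2(C)[C@H]1C | intermediate
9 | angelic acid | C/C=C(/C)C(=O)O | starting material
10 | angelic 2,4,6-trichlorobenzoic anhydride | C/C=C(/C)C(=O)OC(=O)c1c(Cl)cc(Cl)cc1Cl | intermediate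
11 | (7(11)E)-3β-angeloyloxy-9β,10β-epoxy-8-oxoeremophil-7(11)-en-12-al | C/C=C(/C)C(=O)O[C@H]1CC[C@]2(O3)[C@@H]3C(=O)/C(=C(/C=O)C)C[C@]2(C)[C@H]1C | intermediate
12 | (3S,4R,5R,9R,10R,11R)-3β-angeloyloxy-9β,10β-epoxy-8-oxoeremophil-6-en-12-oic acid | C/C=C(/C)C(=O)O[C@H]1CC[C@]2(O3)[C@@H]3C(=O)C([C@@H](C)C(=O)O)=C[C@]2(C)[C@H]1C | intermediate
13 | (3S,4R,5R,10S,11R)-3β-angeloyloxy-10β-hydroxy-8-oxoeremophil-6-en-12-oic acid | C/C=C(/C)C(=O)O[C@H]1CC[C@]2(O3... 

Correction of the last line, full entry:
13 | (3S,4R,5R,10S,11R)-3β-angeloyloxy-10β-hydroxy-8-oxoeremophil-6-en-12-oic acid | C/C=C(/C)C(=O)O[C@H]1CC[C@]2(O)CC(=O)C([C@@H](C)C(=O)O)=C[C@]2(C)[C@H]1C | target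

Total step count: 8. Longest linear sequence: 8 (1 to 13).

**Steps most likely to fail**

Step 1 may fail on two counts. Enantioselection by protonation and proton loss towards C3 (rather than C15 or C5) are both unproven. The fallback sets out from 1 and returns at 3. Germacrone is cyclised with TsOH·H2O in CH2Cl2 to the racemate, which is 2 together with its mirror image ent-eudesma-3,7(11)-dien-8-one F1. The absolute configuration is then set by the oxidant instead of the acid. A Shi epoxidation (fructose-derived ketone matched to the open α face of 2, KHSO5, K2CO3, MeCN/dimethoxymethane/water, 0 °C) is run as a kinetic resolution to about 45% conversion. It delivers 3 and leaves F1 unreacted.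

Step 3 may stop early. The C4 cation may lose a proton to give allylic alcohols, or H3 may shift to give a 3-ketone, before the H/CH3 shifts occur. The fallback sets out from 2 and returns at 5, and it creates the C5 cation directly.
- TsOH in warm benzene moves the alkene to the tetrasubstituted position, giving (10R)-eudesma-4,7(11)-dien-8-one F2.
- mCPBA gives 4α,5α-epoxyeudesm-7(11)-en-8-one F3.
- BF3·OEt2 opens C5–O with anti-periplanar migration of the 10β-methyl and loss of H9, giving 4α-hydroxyeremophila-7(11),9-dien-8-one F4.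
- SOCl2/pyridine removes the axial alcohol together with the axial 3β-H, giving eremophila-3,7(11),9-trien-8-one F5.
- mCPBA attacks the only electron-rich alkene from the α face, giving 3α,4α-epoxyeremophila-7(11),9-dien-8-one F6.
- A Meinwald rearrangement (MgBr2·OEt2, H shift from C3 to C4) followed by DBU equilibration of C4 to the equatorial 4β-methyl gives 5.

Step 7 may fail if the conjugated acyl azolium hydrolyses before deconjugation, or if the C11 protonation is unselective. The fallback sets out from 11 and returns at 12, and it replaces protonation by catalyst-controlled hydrogenation.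
- Pinnick oxidation (NaClO2, NaH2PO4, 2-methyl-2-butene) gives (7(11)E)-3β-angeloyloxy-9β,10β-epoxy-8-oxoeremophil-7(11)-en-12-oic acid F7.
- Carboxylate-directed hydrogenation with Ru(OAc)2[(R)-BINAP] (or its antipode) and H2 in MeOH leaves the angelate alone and gives (7αH,11R)-3β-angeloyloxy-9β,10β-epoxy-8-oxoeremophilan-12-oic acid F8.
- IBX in DMSO at 65 °C can dehydrogenate only towards C6–C7, because C9 is an oxirane carbon, and gives 12.

**Further compounds**
F1 | step 1 | ent-eudesma-3,7(11)-dien-8-one, (5S,10S) | CC1=CCC[C@@]2(C)CC(=O)C(=C(C)C)C[C@H]12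
F2 | step 3 | (10R)-eudesma-4,7(11)-dien-8-one | CC1=C2CC(=C(C)C)C(=O)C[C@@]2(C)CCC1
F3 | step 3 | 4α,5α-epoxyeudesm-7(11)-en-8-one (10β-CH3) | C[C@@]12CCC[C@]3(C)CC(=O)C(=C(C)C)C[C@@]13O2
F4 | step 3 | 4α-hydroxyeremophila-7(11),9-dien-8-one (4β-CH3, 5β-CH3) | C1CCC2=CC(=O)C(=C(C)C)C[C@]2(C)[C@]1(C)O
F5 | step 3 | eremophila-3,7(11),9-trien-8-one (5β-CH3) | C1=C(C)[C@@]2(C)CC(=C(C)C)C(=O)C=C2CC1
F6 | step 3 | 3α,4α-epoxyeremophila-7(11),9-dien-8-one | C[C@@]12O[C@@H]1CCC3=CC(=O)C(=C(C)C)C[C@]23C
F7 | step 7 | (7(11)E)-3β-angeloyloxy-9β,10β-epoxy-8-oxoeremophil-7(11)-en-12-oic acid | C/C=C(/C)C(=O)O[C@H]1CC[C@]2(O3)[C@@H]3C(=O)/C(=C(/C(=O)O)C)C[C@]2(C)[C@H]1C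
F8 | step 7 | (7αH,11R)-3β-angeloyloxy-9β,10β-epoxy-8-oxoeremophilan-12-oic acid | C/C=C(/C)C(=O)O[C@H]1CC[C@]2(O3)[C@@H]3C(=O)[C@@H]([C@@H](C)C(=O)O)C[C@]2(C)[C@H]1C
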